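**Plan**

- Numbering follows the eremophilane skeleton: decalin C1–C10 with the ketone at C2, C14 = methyl on C5, C15 = methyl on C4, C11–C13 = isopropenyl on C7. The same atom numbers are used for the cage intermediates.
- Retrosynthesis: the ester C–O bonds at O8 and O9 are cut first, C8 and C9 go back to ketone and dimethyl ketal, C7–C11 is cut (acetone aldol) and C3=C4 is restored. Then the C5–C6 bond of ring B is cut as the retron of a [3,3] shift of a 2-vinylbicyclo[2.2.2]oct-5-en-2-ol, followed by the vinyl bond C7–C8 and the two cycloaddition bonds C10–C1 and C3–C2.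
- Enabling feature: the cis junction (C5 methyl, 10-H) beside the vicinal oxygens on C8 and C9 is a dearomatised 2-methoxy-4,5-dimethylphenol in disguise. C8 is the dienone carbonyl, C9 the ketal carbon and C3–C4–C5–C10 the diene, so ring A and the C8–C9 unit can be held in one cage before ring B exists.
- Forward order: phenol → dienone ketal → bicyclo[2.2.2]octenone (ring A carbons plus C8, C9) → vinyl carbinol → ring B by anionic oxy-Cope rearrangement → C7 side chain, C8 and C9 carbinols → C2 enone and its reduction → the two esters.
- Stereochemistry: the absolute sense comes from resolving the cage ketone; the cage dictates the cis fusion (C5, C10); C7, C8 and C9 are set by reagents arriving on the convex face of the cis-decalin; C4 by axial protonation in a dissolving-metal reduction.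

Key step: step 6

Remark: tert-butyldimethyl(vinyloxy)silane is taken to be a purchasable enol ether.

**Step 1**
Reactants: 1 3,4-dimethylphenol
Product: 2 2-bromo-4,5-dimethylphenol
Conditions: NBS (1.0 equiv), i-Pr2NH (0.1 equiv), CH2Cl2, 0 °C
Reagents that add atoms: N-bromosuccinimide, O=C1CCC(=O)N1Br
Why: Amine-mediated electrophilic ortho-bromination of a phenol; the para position is blocked by a methyl group, and of the two ortho positions the one not flanked by the neighbouring methyl should react.

**Step 2**
Reactants: 2 2-bromo-4,5-dimethylphenol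
Product: 3 2-methoxy-4,5-dimethylphenol
Conditions: NaOMe (5 equiv, 25% in MeOH), CuBr (0.1 equiv), DMF, 110 °C
Reagents that add atoms: sodium methoxide, [Na+].[O-]C
Why: Copper-catalysed Ullmann-type methoxylation of an aryl bromide, the established passage from 2-bromo-4-alkylphenols to 2-methoxyphenols, which the free phenoxide tolerates.

**Step 3**
Reactants: 3 2-methoxy-4,5-dimethylphenol; 4 tert-butyldimethyl(vinyloxy)silane
Product: 6 racemic cage ketone (bridgeheads C3 and C10; bridges C4(CH3)=C5(CH3), C8(=O)–C9(OCH3)2 and C2H(OSi-t-BuMe2)–C1H2; silyloxy group endo, syn to the alkene bridge), via dienone ketal 5 (not isolated)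
Conditions: PhI(OAc)2 (1.1 equiv) in MeOH added over 1 h to 3, 4 (8 equiv) and NaHCO3 (3 equiv) in MeOH, 0 °C, then 25 °C
Reagents that add atoms: tert-butyldimethyl(vinyloxy)silane (4), C=CO[Si](C)(C)C(C)(C)C; methanol, CO
Why: Oxidative dearomatisation of the 2-methoxyphenol by the trivalent-iodine reagent in methanol should give dienone ketal 5, which is trapped in an inverse-electron-demand Diels–Alder reaction: the nucleophilic CH2 terminus of the enol ether bonds to the diene carbon next to the ketal and the oxygenated carbon to the one next to the carbonyl, through an endo transition state that sets the three cage stereocentres (C3, C10, C2) in relative sense, while the C4 methyl of 5 slows its self-dimerisation and NaHCO3 protects the silyl enol ether from acetic acid.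

**Step 4**
Reactants: 6 racemic cage ketone
Product: 7 (1S,4S,7S)-7-[(tert-butyldimethylsilyl)oxy]-3,3-dimethoxy-5,6-dimethylbicyclo[2.2.2]oct-5-en-2-one (IUPAC numbering; single enantiomer of 6)
Conditions: preparative HPLC on amylose tris(3,5-dimethylphenylcarbamate), heptane/i-PrOH
Reagents that add atoms: none
Why: Resolution of enantiomers by chromatography on a chiral stationary phase, for which the rigid cage with its ketone, ketal and silyl ether offers well-differentiated contact points; no bond is changed, and the configuration of the retained antipode would be confirmed on a crystalline heavy-atom derivative of the desilylated alcohol.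

**Step 5**
Reactants: 7 cage ketone (single enantiomer); 8 vinylmagnesium bromide
Product: 9 (1S,2R,4S,7S)-7-[(tert-butyldimethylsilyl)oxy]-3,3-dimethoxy-5,6-dimethyl-2-vinylbicyclo[2.2.2]oct-5-en-2-ol (IUPAC numbering; vinyl on C8 syn to the C4=C5 bridge, hydroxyl syn to the C1–C2 bridge)
Conditions: CH2=CHMgBr (2.5 equiv), THF, −78 → 0 °C; then aq. NH4Cl
Reagents that add atoms: vinylmagnesium bromide (8), C=C[Mg]Br
Why: Grignard 1,2-addition to a ketone that cannot enolise (flanked by a bridgehead and the ketal carbon); the reagent should approach over the flat alkene bridge and not past the inward hydrogens of the C1–C2 bridge, which places the vinyl group syn to the alkene as the [3,3] shift demands and sets the C8 carbinol centre.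

**Step 6**
Reactants: 9 vinyl carbinol
Product: 12 cis-decalin ketone (C8 ketone; C9 dimethyl ketal; C3=C4; C2 silyl ether cis to the C5 methyl and to 10-H), via potassium alkoxide 10 (not isolated), via potassium enolate 11 (not isolated)
Conditions: KH (1.5 equiv), 18-crown-6 (1.5 equiv), THF, 0 → 25 °C (to 50 °C if needed); then AcOH (2 equiv) in THF, −78 °C
Reagents that add atoms: none
Why: KH with 18-crown-6 should give the free alkoxide 10, in which the C3–C8 bond is weakened so that the 1,5-diene C6=C7–C8–C3–C4=C5 undergoes a concerted [3,3] sigmatropic shift through the boat enforced by the cage, C5–C6 forming as C3–C8 breaks, to give enolate 11, which AcOH protonates at C7. The closest known reaction type is the anionic oxy-Cope rearrangement of 2-vinylbicyclo[2.2.2]oct-5-en-2-ols from masked o-benzoquinone cycloadducts to cis-decalins; here the receiving alkene carbon C5 is fully substituted, which may slow the shift but should not divert it. Ring B (C5–C10) closes as a six-membered carbocycle by suprafacial sigmatropic bonding of the vinyl terminus C6 to C5 while the bicyclooctene opens, so the cage is converted into the fused decalin without any open-chain cyclisation. The one new stereocentre, quaternary C5, is fixed by the cage, because C6 can reach only the face of the C4=C5 bridge that looks at the C8–C9 bridge, the side on which C9 is bound to C10, so the C5 methyl and 10-H must end cis. The step needs the [3,3] path to win over cycloreversion or loss of the vinyl group; the syn placement of vinyl and alkene from step 5, the strain released from the bicyclooctene and the formation of a stabilised enolate secure this, and the endo silyl ether on C2 points away from the alkoxide and cannot migrate to it.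

**Step 7**
Reactants: 12 cis-decalin ketone; 13 acetone
Product: 15 ketol (C7 carries C(CH3)2OH cis to the C5 methyl), via lithium enolate 14 (not isolated)
Conditions: LiN(i-Pr)2 (1.05 equiv), THF, −78 °C; acetone (3 equiv), −78 °C, 10 min; then AcOH, −78 °C
Reagents that add atoms: acetone (13), CC(C)=O
Why: Directed aldol addition of a regiodefined lithium enolate (C9 carries no hydrogen) to acetone; the concave face of the cis-decalin enolate is screened by ring A, whose C4 and its methyl lie over C7, so acetone should bond to C7 from the convex face and place the side chain cis to the C5 methyl, and the cold acidic quench forestalls retro-aldol and epimerisation.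

**Step 8**
Reactants: 15 ketol
Product: 16 isopropenyl ketone (C7 isopropenyl cis to the C5 methyl; C8 ketone; C9 dimethyl ketal)
Conditions: SOCl2 (1.5 equiv), pyridine, −20 → 0 °C
Reagents that add atoms: none
Why: Dehydration of the tertiary alcohol through its chlorosulfite by E2 loss of a methyl hydrogen; the only ring hydrogen that could lead to the conjugated isopropylidene ketone is the C7 hydrogen on the screened concave face and pyridine is too weak to enolise the ketone, so the isopropenyl isomer is expected and C7 is left untouched.

**Step 9**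
Reactants: 16 isopropenyl ketone
Product: 17 C8 alcohol (8-OH trans to the isopropenyl group, on the face opposite to the C5 methyl; C9 dimethyl ketal)
Conditions: NaBH4, CeCl3·7H2O, MeOH, −78 → −40 °C
Reagents that add atoms: none
Why: Luche-type borohydride reduction of the ketone: with isopropenyl equatorial, ring B sits in the chair whose axial C9 methoxy group covers the concave face, so hydride should enter axially from the convex face anti to that C–O bond and give the equatorial C8 alcohol trans to the isopropenyl group, while CeCl3 keeps the medium non-basic so that the β,γ-unsaturated ketone neither conjugates nor epimerises.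

**Step 10**
Reactants: 17 C8 alcohol
Product: 18 α-hydroxy ketone (C9 ketone; 8-OH; C2 silyl ether retained)
Conditions: PPTS (0.3 equiv), acetone–H2O (10:1), 50 °C
Reagents that add atoms: water, O
Why: Acid-catalysed hydrolysis of the dimethyl ketal, helped by relief of the crowding of the methoxy group that points into the concave face; PPTS is mild enough for the allylic silyl ether, the isopropenyl group and the two enolisable positions C8 and C10 beside the new ketone.

**Step 11**
Reactants: 18 α-hydroxy ketone
Product: 19 cis-8,9-diol (9-OH axial, cis to 8-OH and trans to 10-H; C2 silyl ether; C3=C4)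
Conditions: LiBH(s-Bu)3 (2.5 equiv), THF, −78 °C; then H2O
Reagents that add atoms: none
Why: Ketone reduction by a bulky trialkylborohydride: the axial trajectory at C9 is closed by ring A (C4 is syn-axial and the C2 hydrogen points inward), so hydride should arrive from the open convex side and leave the new C9 hydroxyl axial, cis to the C8 hydroxyl.

**Step 12**
Reactants: 19 cis-8,9-diol
Product: 20 triol (allylic 2-OH; 8-OH; 9-OH)
Conditions: Bu4NF (1.5 equiv), THF, 25 °C
Reagents that add atoms: none
Why: Fluoride-induced cleavage of the silyl ether, driven by Si–F bond formation, under non-acidic conditions that spare the ionisable allylic alcohol and the isopropenyl group.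

**Step 13**
Reactants: 20 triol
Product: 21 enone diol (C2 ketone conjugated with C3=C4; 8-OH; 9-OH)
Conditions: MnO2 (activated, 20 equiv), CH2Cl2, 25 °C
Reagents that add atoms: none
Why: Allylic oxidation with MnO2, which converts allylic alcohols far faster than saturated ones, so only the C2 hydroxyl should be oxidised; conjugate addition of O9 to C4 is disfavoured because it would create a fully substituted carbon next to quaternary C5.

**Step 14**
Reactants: 21 enone diol
Product: 23 keto diol (C2 ketone; C4 methyl equatorial and cis to the C5 methyl; 8-OH; 9-OH), via lithium enolate 22 (not isolated)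
Conditions: Li (6 equiv), NH3 (l)–THF, −78 °C, 21 added last; then isoprene, NH4Cl
Reagents that add atoms: none
Why: Dissolving-metal (Birch-type) conjugate reduction of the enone, which leaves the isolated alkene and the alkoxides alone: the equatorial isopropenyl and C8 hydroxyl lock ring B in the chair that makes C4 axial to it, and the β-carbanion is protonated axially on that face, where the C9 hydroxyl lies directly over C4 and can hand over its proton, so the C4 methyl should end equatorial and cis to the C5 methyl (its epimer would thrust the methyl into ring B), while enolate 22 shields the C2 carbonyl until the quench.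

**Step 15**
Reactants: 23 keto diol
Product: 24 8-O-triethylsilyl ether (9-OH free)
Conditions: Et3SiCl (1.1 equiv), imidazole, CH2Cl2, −20 → 0 °C
Reagents that add atoms: chlorotriethylsilane, CC[Si](Cl)(CC)CC
Why: Silylation of a secondary alcohol, selective for the equatorial C8 hydroxyl because the C9 hydroxyl is axial on the concave face beside C4–H, which tells the two oxygens apart.

**Step 16**
Reactants: 24 8-O-triethylsilyl ether; 25 tiglic acid
Product: 26 9-O-tigloyl 8-O-triethylsilyl ether
Conditions: 25 (4 equiv), 2,4,6-trichlorobenzoyl chloride (4 equiv), Et3N, toluene, 25 °C; then 24, DMAP (4 equiv), toluene, 80 °C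
Reagents that add atoms: tiglic acid (25), C/C=C(\C)C(=O)O
Why: Yamaguchi esterification through the mixed 2,4,6-trichlorobenzoic anhydride and the acylpyridinium salt, the standard way to tigloylate a hindered secondary alcohol; the silyl group on O8 can neither migrate nor be acylated under amine bases (an acetate there could shift to O9 and free the more reactive O8), and the E tiglate is the stable geometry.

**Step 17**
Reactants: 26 9-O-tigloyl 8-O-triethylsilyl ether
Product: 27 8-hydroxy 9-tiglate
Conditions: HF·pyridine, pyridine–THF, 0 °C
Reagents that add atoms: none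
Why: Fluoride cleavage of the triethylsilyl ether under buffered acidic conditions, so that no alkoxide is formed next to the tiglate and the acyl group should stay on O9.

**Step 18**
Reactants: 27 8-hydroxy 9-tiglate
Product: 28 CNP0204573.1
Conditions: Ac2O, pyridine, DMAP (0.1 equiv), CH2Cl2, 0 → 25 °C
Reagents that add atoms: acetic anhydride, CC(=O)OC(C)=O
Why: Acetylation of the unhindered equatorial C8 hydroxyl by nucleophilic catalysis, fast enough to outrun any migration of the tigloyl group, completes the target.

**Compound list**

1 | 3,4-dimethylphenol | Cc1ccc(O)cc1C | starting material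
2 | 2-bromo-4,5-dimethylphenol | Cc1cc(O)c(Br)cc1C | intermediate
3 | 2-methoxy-4,5-dimethylphenol | COc1cc(C)c(C)cc1O | intermediate
4 | tert-butyldimethyl(vinyloxy)silane | C=CO[Si](C)(C)C(C)(C)C | starting material
5 | 6,6-dimethoxy-3,4-dimethylcyclohexa-2,4-dien-1-one (dienone ketal, not isolated) | COC1(OC)C=C(C)C(C)=CC1=O | intermediate
6 | racemic 7-[(tert-butyldimethylsilyl)oxy]-3,3-dimethoxy-5,6-dimethylbicyclo[2.2.2]oct-5-en-2-one, silyloxy endo (racemate; SMILES shows one enantiomer) | O=C1[C@@H]2[C@@H](O[Si](C)(C)C(C)(C)C)C[C@@H](C(C)=C2C)C1(OC)OC | intermediate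
7 | (1S,4S,7S)-7-[(tert-butyldimethylsilyl)oxy]-3,3-dimethoxy-5,6-dimethylbicyclo[2.2.2]oct-5-en-2-one | O=C1[C@@H]2[C@@H](O[Si](C)(C)C(C)(C)C)C[C@@H](C(C)=C2C)C1(OC)OC | intermediate
8 | vinylmagnesium bromide | C=C[Mg]Br | starting material
9 | (1S,2R,4S,7S)-7-[(tert-butyldimethylsilyl)oxy]-3,3-dimethoxy-5,6-dimethyl-2-vinylbicyclo[2.2.2]oct-5-en-2-ol (vinyl syn to the alkene bridge) | C=C[C@@]1(O)[C@@H]2[C@@H](O[Si](C)(C)C(C)(C)C)C[C@@H](C(C)=C2C)C1(OC)OC | intermediate
10 | potassium alkoxide of 9 (not isolated) | [K+].C=C[C@@]1([O-])[C@@H]2[C@@H](O[Si](C)(C)C(C)(C)C)C[C@@H](C(C)=C2C)C1(OC)OC | intermediate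
11 | potassium C7=C8 enolate of 12 (not isolated) | [K+].[O-]C1=CC[C@@]2(C)[C@H](C[C@H](O[Si](C)(C)C(C)(C)C)C=C2C)C1(OC)OC | intermediate
12 | cis-decalin ketone: C8 ketone, C9 dimethyl ketal, C3=C4, C4 and C5 methyls, C2 silyl ether cis to the C5 methyl and 10-H | C1C[C@@]2(C)[C@H](C[C@H](O[Si](C)(C)C(C)(C)C)C=C2C)C(OC)(OC)C1=O | intermediate
13 | acetone | CC(C)=O | starting material
14 | lithium C7=C8 enolate of 12 (not isolated) | [Li+].[O-]C1=CC[C@@]2(C)[C@H](C[C@H](O[Si](C)(C)C(C)(C)C)C=C2C)C1(OC)OC | intermediate
15 | ketol: 12 with C(CH3)2OH on C7, cis to the C5 methyl | CC(C)(O)[C@H]1C[C@@]2(C)[C@H](C[C@H](O[Si](C)(C)C(C)(C)C)C=C2C)C(OC)(OC)C1=O | intermediate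
16 | isopropenyl ketone: 12 with isopropenyl on C7, cis to the C5 methyl | C=C(C)[C@H]1C[C@@]2(C)[C@H](C[C@H](O[Si](C)(C)C(C)(C)C)C=C2C)C(OC)(OC)C1=O | intermediate
17 | C8 alcohol: 8-OH trans to isopropenyl, C9 dimethyl ketal | C=C(C)[C@H]1C[C@@]2(C)[C@H](C[C@H](O[Si](C)(C)C(C)(C)C)C=C2C)C(OC)(OC)[C@@H]1O | intermediate
18 | α-hydroxy ketone: C9 ketone, 8-OH | C=C(C)[C@H]1C[C@@]2(C)[C@H](C[C@H](O[Si](C)(C)C(C)(C)C)C=C2C)C(=O)[C@@H]1O | intermediate
19 | cis-8,9-diol: both hydroxyls on the face opposite to the C5 methyl and 10-H, C2 silyl ether | C=C(C)[C@H]1C[C@@]2(C)[C@H](C[C@H](O[Si](C)(C)C(C)(C)C)C=C2C)[C@H](O)[C@@H]1O | intermediate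
20 | triol: 2-OH (allylic), 8-OH, 9-OH | C=C(C)[C@H]1C[C@@]2(C)[C@H](C[C@H](O)C=C2C)[C@H](O)[C@@H]1O | intermediate
21 | enone diol: C2 ketone, C3=C4, 8-OH, 9-OH | C=C(C)[C@H]1C[C@@]2(C)[C@H](CC(=O)C=C2C)[C@H](O)[C@@H]1O | intermediate
22 | lithium C2=C3 enolate of 23 (not isolated) | [Li+].C=C(C)[C@H]1C[C@@]2(C)[C@H](CC([O-])=C[C@@H]2C)[C@H](O)[C@@H]1O | intermediate
23 | keto diol: C2 ketone, C4 methyl cis to C5 methyl, 8-OH, 9-OH | C=C(C)[C@H]1C[C@@]2(C)[C@H](CC(=O)C[C@@H]2C)[C@H](O)[C@@H]1O | intermediate
24 | 8-O-triethylsilyl ether of 23 | C=C(C)[C@H]1C[C@@]2(C)[C@H](CC(=O)C[C@@H]2C)[C@H](O)[C@@H]1O[Si](CC)(CC)CC | intermediate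
25 | tiglic acid, (E)-2-methylbut-2-enoic acid | C/C=C(\C)C(=O)O | starting material
26 | 9-O-tigloyl 8-O-triethylsilyl ether | C=C(C)[C@H]1C[C@@]2(C)[C@H](CC(=O)C[C@@H]2C)[C@H](OC(=O)/C(C)=C/C)[C@@H]1O[Si](CC)(CC)CC | intermediate
27 | 8-hydroxy 9-tiglate | C=C(C)[C@H]1C[C@@]2(C)[C@H](CC(=O)C[C@@H]2C)[C@H](OC(=O)/C(C)=C/C)[C@@H]1O | intermediate
28 | CNP0204573.1, (4S,5R,7R,8R,9S,10S)-8-acetoxy-9-[(E)-2-methylbut-2-enoyloxy]eremophil-11-en-2-one | C=C(C)[C@H]1C[C@@]2(C)[C@H](CC(=O)C[C@@H]2C)[C@H](OC(=O)/C(C)=C/C)[C@@H]1OC(C)=O | target

**Step count and risks**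

Total step count: 18. Longest linear sequence: 18 steps (1 → 28); compounds 4, 8, 13 and 25 enter as single reagents.

Steps most likely to fail:

1. Step 16 (tigloylation of O9). The acylation may stall, because the C9 hydroxyl sits on the concave face beside C4–H and may rest as a hemiketal with the C2 ketone, and forcing it may strip or shift the silyl group on O8. Fallback: setting out from 24, the oxygen is first acylated with the smaller, saturated acyl donor 2-(diethoxyphosphoryl)propanoic acid (N,N'-dicyclohexylcarbodiimide, DMAP, CH2Cl2) to give the 9-O-phosphonopropionate F7. A Horner–Wadsworth–Emmons olefination with excess acetaldehyde (LiCl, DBU, MeCN, 0 °C) then builds the E-configured 2-methylbut-2-enoate on the oxygen, which returns the route to 26.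

2. Step 7 (aldol at C7). Acetone may approach the enolate from the concave face, giving poor or inverted facial selectivity, or the aldolate may revert. Fallback: setting out from 12, the aldol and the dehydration are run as in steps 7 and 8 without regard to C7, which gives the C7-epimeric ketol F3 and then the C7-epimeric isopropenyl ketone F4. DBU in toluene moves the double bond into conjugation to give the isopropylidene ketone F5, in which C7 is no longer a stereocentre. LiN(i-Pr)2 in THF at −78 °C removes a γ-hydrogen to form the lithium dienolate F6, and kinetic protonation at C7 with AcOH at −78 °C should deliver the proton to the face acetone had preferred, leaving the isopropenyl group on the opposite, wanted face. The route is rejoined at 16.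

3. Step 3 (dearomatisation and cycloaddition). The silyl enol ether may be consumed by methanolysis or by the oxidant before it traps the dienone, which would then dimerise. Fallback: setting out from 3, the oxidation is run under the same conditions in the presence of benzyl vinyl ether, an enol ether that withstands acidic methanol, to give the racemic endo benzyl ether adduct F1. Hydrogenolysis (H2, Pd/C, EtOAc; the tetrasubstituted bridge alkene should be inert) gives the racemic endo alcohol F2, and silylation (t-BuMe2SiCl, imidazole, DMF) returns the route to 6.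

**Further compounds**

F1 | step 3 | racemic 7-benzyloxy-3,3-dimethoxy-5,6-dimethylbicyclo[2.2.2]oct-5-en-2-one, benzyloxy endo (SMILES shows one enantiomer) | O=C1[C@@H]2[C@@H](OCc3ccccc3)C[C@@H](C(C)=C2C)C1(OC)OC
F2 | step 3 | racemic 7-hydroxy-3,3-dimethoxy-5,6-dimethylbicyclo[2.2.2]oct-5-en-2-one, hydroxyl endo (SMILES shows one enantiomer) | O=C1[C@@H]2[C@@H](O)C[C@@H](C(C)=C2C)C1(OC)OC
F3 | step 7 | C7 epimer of ketol 15 | CC(C)(O)[C@@H]1C[C@@]2(C)[C@H](C[C@H](O[Si](C)(C)C(C)(C)C)C=C2C)C(OC)(OC)C1=O
F4 | step 7 | C7 epimer of isopropenyl ketone 16 | C=C(C)[C@@H]1C[C@@]2(C)[C@H](C[C@H](O[Si](C)(C)C(C)(C)C)C=C2C)C(OC)(OC)C1=O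
F5 | step 7 | isopropylidene ketone (C7=C11 conjugated with the C8 ketone) | CC(C)=C1C[C@@]2(C)[C@H](C[C@H](O[Si](C)(C)C(C)(C)C)C=C2C)C(OC)(OC)C1=O
F6 | step 7 | lithium dienolate of F5 (C7=C8 enolate carrying isopropenyl on C7) | [Li+].[O-]C1=C(C(C)=C)C[C@@]2(C)[C@H](C[C@H](O[Si](C)(C)C(C)(C)C)C=C2C)C1(OC)OC
F7 | step 16 | 9-O-[2-(diethoxyphosphoryl)propanoyl] 8-O-triethylsilyl ether of 23 | C=C(C)[C@H]1C[C@@]2(C)[C@H](CC(=O)C[C@@H]2C)[C@H](OC(=O)C(C)P(=O)(OCC)OCC)[C@@H]1O[Si](CC)(CC)CC
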